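**Retrosynthetic overview**

1. Feature: in ring A (the acyl ring) the C3 formyl and C4 hydroxyl are neighbours, C3 sits between the oxygen-bearing C2 and C4, and C5–H is open. Both groups are therefore brought in together by adding DMF across a C3–C4 aryne, so no electrophilic formylation has to choose between C3 and C5.
2. Target ⇒ (hydrogenolysis of three benzyl ethers) tribenzyl salicylaldehyde depside ⇒ (CsF, DMF: C4–O and C3–CHO bonds) tribenzyl depside with C3–SiMe3 and C4–OTf.
3. Depside C(=O)–O5 bond ⇒ ring A acid chloride + ring B C5 phenol. The ring B phenol ⇒ atraric acid by C5 Rieche formylation, benzylation and Baeyer–Villiger oxidation.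
4. Ring A acid ⇒ 2,4-dihydroxy-6-methylbenzaldehyde. The C4 carbamate and C2 benzyl ether steer lithiation/silylation to C3. The C1 carbon travels as a dimethyl acetal and is oxidised last, because an ester at C1 would be deprotonated at the C6 methyl group by the base and could not be saponified beside SiMe3 and OTf.
5. No ring is built: both benzene rings are bought, and the only ring closed, the four-membered benzoxete of the key step, opens again.

Key step: step 12

Assumption: 2,4-dihydroxy-6-methylbenzaldehyde and methyl 2,4-dihydroxy-3,6-dimethylbenzoate are taken as purchasable; the target has no stereocentre, so no stereocontrol is required.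

**Route**

Step 1
Reactants: 1 2,4-dihydroxy-6-methylbenzaldehyde
Product: 2 4-formyl-3-hydroxy-5-methylphenyl N,N-diethylcarbamate
Conditions: Et2NCOCl (1.05 equiv), K2CO3, MeCN, 60 °C
Reagents that add atoms: N,N-diethylcarbamoyl chloride, CCN(CC)C(Cl)=O
Why: Selective O-acylation (carbamoylation): the C2 hydroxyl is tied up in a hydrogen bond to the formyl group, so only the free, more acidic C4 phenoxide should be acylated.

Step 2
Reactants: 2 4-formyl-3-hydroxy-5-methylphenyl N,N-diethylcarbamate
Product: 3 3-(benzyloxy)-4-formyl-5-methylphenyl N,N-diethylcarbamate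
Conditions: BnBr, K2CO3, MeCN, reflux
Reagents that add atoms: benzyl bromide, BrCc1ccccc1
Why: Williamson ether synthesis on the remaining chelated C2 phenol; the tertiary carbamate has no N–H and is inert to carbonate.

Step 3
Reactants: 3 3-(benzyloxy)-4-formyl-5-methylphenyl N,N-diethylcarbamate
Product: 4 3-(benzyloxy)-4-(dimethoxymethyl)-5-methylphenyl N,N-diethylcarbamate
Conditions: HC(OMe)3, p-TsOH·H2O (cat.), MeOH, rt; Et3N quench
Reagents that add atoms: trimethyl orthoformate, COC(OC)OC
Why: Acid-catalysed acetalisation with the orthoformate as water scavenger masks the electrophilic C1 carbon before metalation, and unlike an ester the acetal does not acidify the C6 methyl group.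

Step 4
Reactants: 4 3-(benzyloxy)-4-(dimethoxymethyl)-5-methylphenyl N,N-diethylcarbamate
Product: 6 3-(benzyloxy)-4-(dimethoxymethyl)-5-methyl-2-(trimethylsilyl)phenyl N,N-diethylcarbamate, via aryllithium 5 (not isolated)
Conditions: LiN(iPr)2, THF, −78 °C; Me3SiCl, −78 °C → rt
Reagents that add atoms: chlorotrimethylsilane, C[Si](C)(C)Cl; lithium diisopropylamide, [Li+].CC(C)[N-]C(C)C (lithium of 5 only)
Why: Directed ortho-metalation: ring A C3–H lies between the carbamate and the benzyloxy group and is the only proton the amide base can remove (it is too weak for the benzylic OCH2 or the C6 methyl), and at −78 °C the aryllithium should be silylated before an anionic ortho-Fries shift sets in.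

Step 5
Reactants: 6 3-(benzyloxy)-4-(dimethoxymethyl)-5-methyl-2-(trimethylsilyl)phenyl N,N-diethylcarbamate
Product: 7 3-(benzyloxy)-4-(dimethoxymethyl)-5-methyl-2-(trimethylsilyl)phenol
Conditions: LiAlH4, THF, 0 °C → reflux; aq. potassium sodium tartrate work-up
Reagents that add atoms: none
Why: Hydride reduction of the aryl carbamate expels the phenoxide under non-hydrolytic conditions that spare the aryl–silicon bond, the acetal and the benzyl ether, whereas hot hydroxide would risk protodesilylation.

Step 6
Reactants: 7 3-(benzyloxy)-4-(dimethoxymethyl)-5-methyl-2-(trimethylsilyl)phenol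
Product: 9 3-(benzyloxy)-4-formyl-5-methyl-2-(trimethylsilyl)phenyl trifluoromethanesulfonate, via acetal triflate 8 (not isolated)
Conditions: PhNTf2, DBU, MeCN, rt → 40 °C; then 1 M HCl, THF, rt
Reagents that add atoms: N-phenylbis(trifluoromethanesulfonimide), O=S(=O)(N(c1ccccc1)S(=O)(=O)C(F)(F)F)C(F)(F)F; water, O
Why: O-sulfonylation of the hindered ortho-silylphenoxide with a mild triflyl donor, followed by acid-catalysed acetal hydrolysis, which the aryl–silicon bond should withstand once the ring carries the withdrawing triflate.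

Step 7
Reactants: 9 3-(benzyloxy)-4-formyl-5-methyl-2-(trimethylsilyl)phenyl trifluoromethanesulfonate
Product: 10 2-(benzyloxy)-6-methyl-4-(trifluoromethylsulfonyloxy)-3-(trimethylsilyl)benzoic acid
Conditions: NaClO2, NaH2PO4, 2-methylbut-2-ene, t-BuOH/THF/H2O, rt
Reagents that add atoms: sodium chlorite, [Na+].[O-]Cl=O
Why: Pinnick oxidation brings the hindered aldehyde to the acid at mildly acidic pH without base or fluoride, and the alkene removes HOCl before it can cause ipso-chlorodesilylation.

Step 8
Reactants: 11 methyl 2,4-dihydroxy-3,6-dimethylbenzoate (atraric acid)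
Product: 12 methyl 5-formyl-2,4-dihydroxy-3,6-dimethylbenzoate
Conditions: Cl2CHOMe, TiCl4, CH2Cl2, 0 °C → rt; ice/1 M HCl
Reagents that add atoms: dichloromethyl methyl ether, COC(Cl)Cl; water, O
Why: Rieche formylation: ring B C5 is the only free ring position and lies ortho to the titanium-bound C4 phenoxide and para to the C2 hydroxyl, so regiochemistry is not in question.

Step 9
Reactants: 12 methyl 5-formyl-2,4-dihydroxy-3,6-dimethylbenzoate
Product: 13 methyl 2,4-bis(benzyloxy)-5-formyl-3,6-dimethylbenzoate
Conditions: BnBr (2.5 equiv), Cs2CO3, MeCN, reflux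
Reagents that add atoms: benzyl bromide, BrCc1ccccc1
Why: Double Williamson ether synthesis; the caesium phenoxides are reactive enough to overcome chelation and the flanking C3 methyl group.

Step 10
Reactants: 13 methyl 2,4-bis(benzyloxy)-5-formyl-3,6-dimethylbenzoate
Product: 15 methyl 2,4-bis(benzyloxy)-5-hydroxy-3,6-dimethylbenzoate, via aryl formate 14 (not isolated)
Conditions: mCPBA, CH2Cl2, rt; aq. Na2S2O3/NaHCO3 wash; then K2CO3 (cat.), MeOH, 0 °C
Reagents that add atoms: 3-chloroperoxybenzoic acid, OOC(=O)c1cccc(Cl)c1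
Why: Baeyer–Villiger (Dakin-type) oxidation in which the aryl group, enriched by ortho and para benzyloxy groups, migrates in preference to hydride; carbonate-catalysed methanolysis then removes the formyl group while the hindered methyl ester is unaffected.

Step 11
Reactants: 10 2-(benzyloxy)-6-methyl-4-(trifluoromethylsulfonyloxy)-3-(trimethylsilyl)benzoic acid; 15 methyl 2,4-bis(benzyloxy)-5-hydroxy-3,6-dimethylbenzoate
Product: 17 methyl 2,4-bis(benzyloxy)-5-{[2-(benzyloxy)-6-methyl-4-(trifluoromethylsulfonyloxy)-3-(trimethylsilyl)benzoyl]oxy}-3,6-dimethylbenzoate, via acid chloride 16 (not isolated)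
Conditions: 1-chloro-N,N,2-trimethylprop-1-en-1-amine, CH2Cl2, 0 °C → rt; then 15, Et3N, DMAP, CH2Cl2, rt → 40 °C
Reagents that add atoms: 1-chloro-N,N,2-trimethylprop-1-en-1-amine, CC(C)=C(Cl)N(C)C (supplies only the chlorine of 16; none of its atoms stays in 17)
Why: Neutral acid chloride formation with an α-chloroenamine followed by DMAP-catalysed esterification (nucleophilic acyl-transfer catalysis); no fluoride, alkoxide or strong acid is present, so the silyl/triflate pair should stay dormant.

Step 12
Reactants: 17 methyl 2,4-bis(benzyloxy)-5-{[2-(benzyloxy)-6-methyl-4-(trifluoromethylsulfonyloxy)-3-(trimethylsilyl)benzoyl]oxy}-3,6-dimethylbenzoate; 18 N,N-dimethylformamide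
Product: 22 methyl 2,4-bis(benzyloxy)-5-{[2-(benzyloxy)-3-formyl-4-hydroxy-6-methylbenzoyl]oxy}-3,6-dimethylbenzoate, via aryne 19 (not isolated), via benzoxete 20 (not isolated), via ortho-quinone methide 21 (not isolated)
Conditions: CsF (3 equiv), dry 18 as solvent (0.02 M), slow addition of 17, rt → 40 °C; then H2O, pH 5 buffer work-up
Reagents that add atoms: water, O
Why: Fluoride attacks the C3 silicon of 17 and the C4 triflate departs, the established 1,2-elimination of ortho-silylaryl triflates, to give aryne 19. The carbonyl oxygen of 18, present in solvent excess, adds to C4 and the C3 aryl anion closes on the iminium carbon (4-exo-trig) to benzoxete 20, whose O–CH bond opens electrocyclically to the ortho-quinone methide 21, so no ring is retained and the C4–O and C3–C bonds are made in one fixed order. Water hydrolyses the enaminone-like 21 to the salicylaldehyde 22 with loss of dimethylamine. The closest known reaction type is the formal insertion of arynes into the C=O bond of formamides, which with 3-alkoxyarynes gives 6-alkoxysalicylaldehydes. The selectivity needed is regiochemical, and it is secured by the inductively withdrawing C2 benzyloxy group (backed by the C1 acyl group), which distorts the aryne so that C4 is the electrophilic terminus and the negative charge builds up at C3 next to it. No stereocentre survives, the tetra-ortho-substituted depside ester and the hindered methyl ester should resist CsF, and slow addition at high dilution keeps the aryne away from amine or phenoxide, which are released only at the aqueous quench.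

Step 13
Reactants: 22 methyl 2,4-bis(benzyloxy)-5-{[2-(benzyloxy)-3-formyl-4-hydroxy-6-methylbenzoyl]oxy}-3,6-dimethylbenzoate
Product: 23 methyl 5-[(3-formyl-2,4-dihydroxy-6-methylbenzoyl)oxy]-2,4-dihydroxy-3,6-dimethylbenzoate (target)
Conditions: H2 (1 atm), Pd/C (10 wt% Pd), EtOAc, rt, stopped after three equivalents of H2
Reagents that add atoms: none
Why: Catalytic hydrogenolysis of the three aryl benzyl ethers under neutral conditions; the formyl group, held by hydrogen bonds from the C2 and C4 hydroxyls, should be reduced much more slowly, and the absence of base avoids a shift of the acyl group from O5 to the freed neighbouring O4 of ring B.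

**Compound list**

1 | 2,4-dihydroxy-6-methylbenzaldehyde | O=Cc1c(C)cc(O)cc1O | starting material
2 | 4-formyl-3-hydroxy-5-methylphenyl N,N-diethylcarbamate | CCN(CC)C(=O)Oc1cc(C)c(C=O)c(O)c1 | intermediate
3 | 3-(benzyloxy)-4-formyl-5-methylphenyl N,N-diethylcarbamate | CCN(CC)C(=O)Oc1cc(C)c(C=O)c(OCc2ccccc2)c1 | intermediate
4 | 3-(benzyloxy)-4-(dimethoxymethyl)-5-methylphenyl N,N-diethylcarbamate | CCN(CC)C(=O)Oc1cc(C)c(C(OC)OC)c(OCc2ccccc2)c1 | intermediate
5 | 2-lithio derivative of 4 (aryllithium at ring A C3) | CCN(CC)C(=O)Oc1cc(C)c(C(OC)OC)c(OCc2ccccc2)c1[Li] | intermediate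
6 | 3-(benzyloxy)-4-(dimethoxymethyl)-5-methyl-2-(trimethylsilyl)phenyl N,N-diethylcarbamate | CCN(CC)C(=O)Oc1cc(C)c(C(OC)OC)c(OCc2ccccc2)c1[Si](C)(C)C | intermediate
7 | 3-(benzyloxy)-4-(dimethoxymethyl)-5-methyl-2-(trimethylsilyl)phenol | COC(OC)c1c(C)cc(O)c([Si](C)(C)C)c1OCc1ccccc1 | intermediate
8 | 3-(benzyloxy)-4-(dimethoxymethyl)-5-methyl-2-(trimethylsilyl)phenyl trifluoromethanesulfonate | COC(OC)c1c(C)cc(OS(=O)(=O)C(F)(F)F)c([Si](C)(C)C)c1OCc1ccccc1 | intermediate
9 | 3-(benzyloxy)-4-formyl-5-methyl-2-(trimethylsilyl)phenyl trifluoromethanesulfonate | O=Cc1c(C)cc(OS(=O)(=O)C(F)(F)F)c([Si](C)(C)C)c1OCc1ccccc1 | intermediate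
10 | 2-(benzyloxy)-6-methyl-4-(trifluoromethylsulfonyloxy)-3-(trimethylsilyl)benzoic acid | OC(=O)c1c(C)cc(OS(=O)(=O)C(F)(F)F)c([Si](C)(C)C)c1OCc1ccccc1 | intermediate
11 | methyl 2,4-dihydroxy-3,6-dimethylbenzoate (atraric acid) | COC(=O)c1c(C)cc(O)c(C)c1O | starting material
12 | methyl 5-formyl-2,4-dihydroxy-3,6-dimethylbenzoate | COC(=O)c1c(C)c(C=O)c(O)c(C)c1O | intermediate
13 | methyl 2,4-bis(benzyloxy)-5-formyl-3,6-dimethylbenzoate | COC(=O)c1c(C)c(C=O)c(OCc2ccccc2)c(C)c1OCc1ccccc1 | intermediate
14 | methyl 2,4-bis(benzyloxy)-5-(formyloxy)-3,6-dimethylbenzoate | COC(=O)c1c(C)c(OC=O)c(OCc2ccccc2)c(C)c1OCc1ccccc1 | intermediate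
15 | methyl 2,4-bis(benzyloxy)-5-hydroxy-3,6-dimethylbenzoate | COC(=O)c1c(C)c(O)c(OCc2ccccc2)c(C)c1OCc1ccccc1 | intermediate
16 | 2-(benzyloxy)-6-methyl-4-(trifluoromethylsulfonyloxy)-3-(trimethylsilyl)benzoyl chloride | ClC(=O)c1c(C)cc(OS(=O)(=O)C(F)(F)F)c([Si](C)(C)C)c1OCc1ccccc1 | intermediate
17 | methyl 2,4-bis(benzyloxy)-5-{[2-(benzyloxy)-6-methyl-4-(trifluoromethylsulfonyloxy)-3-(trimethylsilyl)benzoyl]oxy}-3,6-dimethylbenzoate | COC(=O)c1c(C)c(OC(=O)c2c(C)cc(OS(=O)(=O)C(F)(F)F)c([Si](C)(C)C)c2OCc2ccccc2)c(OCc2ccccc2)c(C)c1OCc1ccccc1 | intermediate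
18 | N,N-dimethylformamide | CN(C)C=O | starting material
19 | ring A C3–C4 aryne of the tribenzyl depside | COC(=O)c1c(C)c(OC(=O)C2=C(OCc3ccccc3)C#CC=C2C)c(OCc2ccccc2)c(C)c1OCc1ccccc1 | intermediate
20 | 2-(dimethylamino)-2H-benzoxete fused at ring A C3–C4 (racemic, transient) | COC(=O)c1c(C)c(OC(=O)c2c(C)cc3OC(N(C)C)c3c2OCc2ccccc2)c(OCc2ccccc2)c(C)c1OCc1ccccc1 | intermediate
21 | ring A ortho-quinone methide (C4 ketone, C3 dimethylaminomethylene) | COC(=O)c1c(C)c(OC(=O)C2=C(OCc3ccccc3)C(=CN(C)C)C(=O)C=C2C)c(OCc2ccccc2)c(C)c1OCc1ccccc1 | intermediate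
22 | methyl 2,4-bis(benzyloxy)-5-{[2-(benzyloxy)-3-formyl-4-hydroxy-6-methylbenzoyl]oxy}-3,6-dimethylbenzoate | COC(=O)c1c(C)c(OC(=O)c2c(C)cc(O)c(C=O)c2OCc2ccccc2)c(OCc2ccccc2)c(C)c1OCc1ccccc1 | intermediate
23 | methyl 5-[(3-formyl-2,4-dihydroxy-6-methylbenzoyl)oxy]-2,4-dihydroxy-3,6-dimethylbenzoate | COC(=O)c1c(C)c(OC(=O)c2c(C)cc(O)c(C=O)c2O)c(O)c(C)c1O | target

**Step count**

- Total steps: 13 (seven to the ring A acid, three to the ring B phenol, three after convergence).
- Longest linear sequence: 10 steps (steps 1–7, 11, 12, 13).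

**Steps most likely to fail**

1. Step 12.
   - What may go wrong: the weakly nucleophilic formamide oxygen may lose the race for the aryne to fluoride. It may also lose it to dimethylamine released by adventitious water, or to phenoxide formed early. Part of the oxygen may add at C3, and long fluoride contact may erode the depside ester.
   - Fallback (from 17, back at 22): the silicon serves as a placeholder for carbon instead of as an aryne trigger.
     - Ipso-iododesilylation with ICl (CH2Cl2, 0 °C) should give the iodo triflate F1.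
     - Et4NOH in dioxane at rt cleaves the S–O bond of the triflate to give the iodophenol F2.
     - MeMgCl/LiCl then iPrMgCl (THF, −20 °C) deprotonates the phenol and exchanges iodine for magnesium, giving the magnesiated magnesium phenoxide F3.
     - F3 is formylated with 18 (Bouveault aldehyde synthesis) and gives 22 on mildly acidic work-up. The route continues with step 13.

2. Step 11.
   - What may go wrong: acyl transfer between a 2,6-disubstituted acyl chloride and a 2,6-disubstituted phenol may stall. The heat or stronger base needed to force it could set off the silyl/triflate pair too early.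
   - Fallback (from 7, back at 17): the triflate is installed only after the rings are joined.
     - Allyl bromide/K2CO3 (acetone, reflux) converts 7 into the allyl ether acetal F4.
     - PPTS in aqueous acetone frees the aldehyde F5.
     - Pinnick oxidation as in step 7 gives the acid F6.
     - The α-chloroenamine gives the acid chloride F7.
     - F7 can now be heated with 15, Et3N and stoichiometric DMAP in toluene at 90 °C to give the depside allyl ether F8.
     - Tsuji–Trost deallylation (Pd(PPh3)4, morpholine, THF, rt) gives the depside phenol F9.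
     - PhNTf2/DBU as in step 6 gives 17.

3. Step 13.
   - What may go wrong: the formyl group may be over-reduced to hydroxymethyl or methyl. The hindered benzyl ethers may cleave incompletely. The acyl group may migrate to the neighbouring ring B oxygen during a prolonged reaction.
   - Fallback (from 22, back at 23): non-reductive Lewis acid debenzylation with BCl3 and pentamethylbenzene as benzyl cation scavenger (CH2Cl2, −78 °C, methanol quench). This leaves aldehyde and esters at their oxidation level and makes no new isolated compound.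

**Further compounds**

F1 | step 12 | methyl 2,4-bis(benzyloxy)-5-{[2-(benzyloxy)-3-iodo-6-methyl-4-(trifluoromethylsulfonyloxy)benzoyl]oxy}-3,6-dimethylbenzoate | COC(=O)c1c(C)c(OC(=O)c2c(C)cc(OS(=O)(=O)C(F)(F)F)c(I)c2OCc2ccccc2)c(OCc2ccccc2)c(C)c1OCc1ccccc1
F2 | step 12 | methyl 2,4-bis(benzyloxy)-5-{[2-(benzyloxy)-4-hydroxy-3-iodo-6-methylbenzoyl]oxy}-3,6-dimethylbenzoate | COC(=O)c1c(C)c(OC(=O)c2c(C)cc(O)c(I)c2OCc2ccccc2)c(OCc2ccccc2)c(C)c1OCc1ccccc1
F3 | step 12 | C3-chloromagnesio C4-chloromagnesium phenoxide derived from F2 | COC(=O)c1c(C)c(OC(=O)c2c(C)cc(O[Mg]Cl)c([Mg]Cl)c2OCc2ccccc2)c(OCc2ccccc2)c(C)c1OCc1ccccc1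
F4 | step 11 | [6-(allyloxy)-2-(benzyloxy)-3-(dimethoxymethyl)-4-methylphenyl]trimethylsilane | COC(OC)c1c(C)cc(OCC=C)c([Si](C)(C)C)c1OCc1ccccc1
F5 | step 11 | 4-(allyloxy)-2-(benzyloxy)-6-methyl-3-(trimethylsilyl)benzaldehyde | O=Cc1c(C)cc(OCC=C)c([Si](C)(C)C)c1OCc1ccccc1
F6 | step 11 | 4-(allyloxy)-2-(benzyloxy)-6-methyl-3-(trimethylsilyl)benzoic acid | OC(=O)c1c(C)cc(OCC=C)c([Si](C)(C)C)c1OCc1ccccc1
F7 | step 11 | 4-(allyloxy)-2-(benzyloxy)-6-methyl-3-(trimethylsilyl)benzoyl chloride | ClC(=O)c1c(C)cc(OCC=C)c([Si](C)(C)C)c1OCc1ccccc1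
F8 | step 11 | methyl 5-{[4-(allyloxy)-2-(benzyloxy)-6-methyl-3-(trimethylsilyl)benzoyl]oxy}-2,4-bis(benzyloxy)-3,6-dimethylbenzoate | COC(=O)c1c(C)c(OC(=O)c2c(C)cc(OCC=C)c([Si](C)(C)C)c2OCc2ccccc2)c(OCc2ccccc2)c(C)c1OCc1ccccc1
F9 | step 11 | methyl 2,4-bis(benzyloxy)-5-{[2-(benzyloxy)-4-hydroxy-6-methyl-3-(trimethylsilyl)benzoyl]oxy}-3,6-dimethylbenzoate | COC(=O)c1c(C)c(OC(=O)c2c(C)cc(O)c([Si](C)(C)C)c2OCc2ccccc2)c(OCc2ccccc2)c(C)c1OCc1ccccc1
F0 | step 13 | none | none
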